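The route rests on cleaving both C–CH3 bonds at the quaternary carbon C4 of ring A, the enolised 2-isobutyryl-4,4-dimethylcyclohexane-1,3,5-trione ring. C4 lies between the oxygen-bearing carbons C3 and C5, exactly where the bridged isobutyrylphloroglucinol ring of the precursor has its only unsubstituted carbon. One base-mediated double C-methylation with iodomethane therefore dearomatises that arene and completes the target. The precursor is the all-aromatic methylene-bridged dimer: isobutyrylphloroglucinol linked through CH2 to C8 of 6-isobutyryl-5,7-dihydroxy-2,2-dimethyl-2H-chromene (benzene ring B, pyran ring C). It is assembled convergently from the chromene Mannich base and isobutyrylphloroglucinol, so chromene regiochemistry and the unsymmetrical bridge are fixed before the risky step.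

Key step: step 5

Remark: ring A is an equilibrating enolised 2-acylcyclohexane-1,3,5-trione; the drawn enol form stands for the whole set and is numbered as cyclohexa-2,5-dien-1-one (C1 carbonyl, C2 acyl, C4 gem-dimethyl, C6 bridge).

Step 1
Reactants: 1 phloroglucinol (benzene-1,3,5-triol); 2 isobutyryl chloride (2-methylpropanoyl chloride)
Product: 3 isobutyrylphloroglucinol, 2-methyl-1-(2,4,6-trihydroxyphenyl)propan-1-one
Conditions: AlCl3 (4 equiv), PhNO2, 65 °C; then ice, 1 M HCl
Reagents that add atoms: none
Why: Friedel–Crafts acylation of the threefold-symmetric, strongly activated triol can give only one mono-ketone, and the AlCl3-complexed aryl ketone is deactivated towards a second acylation.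

Step 2
Reactants: 3 isobutyrylphloroglucinol; 4 3-methylbut-2-enal (1.1 equiv)
Product: 6 1-(5,7-dihydroxy-2,2-dimethyl-2H-chromen-6-yl)-2-methylpropan-1-one, via dienyl o-quinone methide 5 (not isolated)
Conditions: ethylenediammonium diacetate (EDDA, 20 mol%), xylene, 140 °C
Reagents that add atoms: none
Why: Amine-salt-catalysed Knoevenagel-type condensation at one of the two equivalent free ring carbons gives dienyl o-quinone methide 5, whose oxa-6π electrocyclisation through the oxygen para to the ketone builds the 2,2-dimethylpyran of 6 and leaves both ketone-flanking hydroxyls free; the 8-acyl regioisomer from closure through an ortho oxygen is expected as a by-product and is removed by chromatography, and the small excess of aldehyde limits a second annulation.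

Step 3
Reactants: 6 1-(5,7-dihydroxy-2,2-dimethyl-2H-chromen-6-yl)-2-methylpropan-1-one; 7 formaldehyde
Product: 8 Mannich base 1-{8-[(dimethylamino)methyl]-5,7-dihydroxy-2,2-dimethyl-2H-chromen-6-yl}-2-methylpropan-1-one
Conditions: 37% aq. CH2O (1.05 equiv), 40% aq. Me2NH (1.2 equiv), EtOH, 0 °C to rt
Reagents that add atoms: dimethylamine, CNC
Why: Phenolic Mannich reaction in which the iminium ion formed from formaldehyde and dimethylamine attacks C8, the only unsubstituted carbon of ring B and activated by both hydroxyls, while the chromene alkene and the hindered isobutyryl α-carbon do not compete at room temperature.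

Step 4
Reactants: 8 Mannich base; 3 isobutyrylphloroglucinol (3 equiv, excess recovered)
Product: 10 1-{3-[(5,7-dihydroxy-2,2-dimethyl-6-(2-methylpropanoyl)-2H-chromen-8-yl)methyl]-2,4,6-trihydroxyphenyl}-2-methylpropan-1-one, via ring B o-quinone methide 9 (not isolated)
Conditions: 1,4-dioxane, 90 °C, N2 sweep
Reagents that add atoms: none
Why: Thermal loss of dimethylamine from the o-hydroxybenzylamine gives o-quinone methide 9 (C8=CH2, C7=O), which undergoes Michael-type Friedel–Crafts C-alkylation by a free ring carbon of 3; the threefold excess of 3 and removal of the amine suppress a second alkylation of 10 and the reverse reaction.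

Step 5
Reactants: 10 methylene-bridged aromatic dimer; 11 iodomethane (2.3 equiv)
Product: 13 3,5-dihydroxy-6-{[5,7-dihydroxy-2,2-dimethyl-6-(2-methylpropanoyl)-2H-chromen-8-yl]methyl}-4,4-dimethyl-2-(2-methylpropanoyl)cyclohexa-2,5-dien-1-one (target), via C-methyl arene 12 (not isolated)
Conditions: NaOMe (5 equiv), MeI (2.3 equiv), degassed MeOH, Ar, 0 °C to rt; then 1 M HCl to pH 2, 0 °C
Reagents that add atoms: none
Why: NaOMe converts 10 into its polyphenoxide, and the phloroglucinol ring, whose three phenoxide oxygens surround the only unsubstituted ring carbon (C5 of the phenyl ring), attacks iodomethane through that carbon in an SN2 reaction and re-aromatises by proton loss to C-methyl arene 12. The phenoxide of 12 is methylated again at the same, now methyl-bearing carbon, which can no longer re-aromatise, so the ring is locked as the enolised 4,4-dimethyl triketone of ring A and rests as its delocalised, weakly nucleophilic anion until acidification. The closest known reaction is the alkylative dearomatisation of acylphloroglucinols to acylfilicinic acids with iodomethane and alkoxide. No ring is closed and no stereocentre is created. The step needs C- over O-methylation, which hydrogen-bonding methanol and the tightly paired sodium counter-ion favour, and it needs both methyl groups on one carbon of the correct ring: ring B has only two phenoxide oxygens and no unsubstituted carbon, and in the phloroglucinol ring the free (then methyl-bearing) carbon is less hindered than the carbon carrying the CH2 bridge and far more nucleophilic than the acyl-bearing carbon. Low temperature, exclusion of air and only a small excess of iodomethane are chosen to limit bridge scrambling, oxidation and a third methylation.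

Compound list
1 | phloroglucinol (benzene-1,3,5-triol) | Oc1cc(O)cc(O)c1 | starting material
2 | isobutyryl chloride (2-methylpropanoyl chloride) | CC(C)C(Cl)=O | starting material
3 | isobutyrylphloroglucinol, 2-methyl-1-(2,4,6-trihydroxyphenyl)propan-1-one | CC(C)C(=O)c1c(O)cc(O)cc1O | intermediate
4 | 3-methylbut-2-enal | CC(C)=CC=O | starting material
5 | dienyl o-quinone methide (not isolated), (6Z)-3,5-dihydroxy-6-(3-methylbut-2-en-1-ylidene)-4-(2-methylpropanoyl)cyclohexa-2,4-dien-1-one | CC(C)C(=O)C1=C(O)/C(=C/C=C(C)C)C(=O)C=C1O | intermediate
6 | 1-(5,7-dihydroxy-2,2-dimethyl-2H-chromen-6-yl)-2-methylpropan-1-one | CC(C)C(=O)c1c(O)cc2OC(C)(C)C=Cc2c1O | intermediate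
7 | formaldehyde | C=O | starting material
8 | Mannich base, 1-{8-[(dimethylamino)methyl]-5,7-dihydroxy-2,2-dimethyl-2H-chromen-6-yl}-2-methylpropan-1-one | CC(C)C(=O)c1c(O)c(CN(C)C)c2OC(C)(C)C=Cc2c1O | intermediate
9 | ring B o-quinone methide (not isolated), 5-hydroxy-2,2-dimethyl-8-methylidene-6-(2-methylpropanoyl)-2H-chromen-7(8H)-one | CC(C)C(=O)C1=C(O)C2=C(OC(C)(C)C=C2)C(=C)C1=O | intermediate
10 | key-step precursor, 1-{3-[(5,7-dihydroxy-2,2-dimethyl-6-(2-methylpropanoyl)-2H-chromen-8-yl)methyl]-2,4,6-trihydroxyphenyl}-2-methylpropan-1-one | CC(C)C(=O)c1c(O)cc(O)c(Cc2c(O)c(C(=O)C(C)C)c(O)c3c2OC(C)(C)C=C3)c1O | intermediate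
11 | iodomethane | CI | starting material
12 | C-methyl arene (not isolated), 1-{3-[(5,7-dihydroxy-2,2-dimethyl-6-(2-methylpropanoyl)-2H-chromen-8-yl)methyl]-2,4,6-trihydroxy-5-methylphenyl}-2-methylpropan-1-one | CC(C)C(=O)c1c(O)c(C)c(O)c(Cc2c(O)c(C(=O)C(C)C)c(O)c3c2OC(C)(C)C=C3)c1O | intermediate
13 | 3,5-dihydroxy-6-{[5,7-dihydroxy-2,2-dimethyl-6-(2-methylpropanoyl)-2H-chromen-8-yl]methyl}-4,4-dimethyl-2-(2-methylpropanoyl)cyclohexa-2,5-dien-1-one | CC(C)C(=O)C1=C(O)C(C)(C)C(O)=C(Cc2c(O)c(C(=O)C(C)C)c(O)c3c2OC(C)(C)C=C3)C1=O | target

Total step count: 5
Longest linear sequence: 5 steps (1 → 3 → 6 → 8 → 10 → 13)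

Steps most likely to fail

Step 5. Under alkoxide the CH2 bridge of the dimer may cleave by retro-Michael reaction and recombine to symmetrical dimers. Methylation may also occur at oxygen, or the second methyl group may enter at the bridge-bearing carbon instead of the methyl-bearing one. The fallback inverts the order of dearomatisation and bridging and sets out from 3. The same NaOMe/MeI dearomatisation in MeOH is run on the monomer, where this reaction type is established, to give isobutyrylfilicinic acid F1 (3,5-dihydroxy-4,4-dimethyl-2-(2-methylpropanoyl)cyclohexa-2,5-dien-1-one). F1, in excess, is then heated with Mannich base 8 in 1,4-dioxane at 90 °C, so that o-quinone methide 9 is trapped by the single ring CH of the enolised triketone. The sequence comes back to the route at 13, and no bridged compound is exposed to alkoxide.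

Step 2. The electrocyclisation may close through an oxygen ortho to the ketone, and the first chromene may be annulated a second time, which erodes the supply of 6. The fallback fixes the pyran oxygen before the C–C bond is made and sets out from 3. Selective O-alkylation of the non-chelated para hydroxyl with 3-chloro-3-methylbut-1-yne (CC(C)(Cl)C#C; K2CO3, KI, catalytic CuI, acetone) gives the aryl propargyl ether 1-{2,6-dihydroxy-4-[(2-methylbut-3-yn-2-yl)oxy]phenyl}-2-methylpropan-1-one F2. Heating F2 in xylene at 140 °C brings about aromatic propargyl Claisen rearrangement, 1,5-hydrogen shift and oxa-6π ring closure with the ether oxygen as ring oxygen. The sequence comes back to the route at 6.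

Step 4. The o-quinone methide may oligomerise or add twice to the phloroglucinol, and the Mannich base may transfer its aminomethyl group, which would give symmetrical by-products. The fallback forms the bridge first on a symmetrical compound and sets out from 3. Condensation of 3 with formaldehyde 7 (0.5 equiv, dilute aqueous KOH, 0 °C to rt, then 1 M HCl) gives bis[2,4,6-trihydroxy-3-(2-methylpropanoyl)phenyl]methane F3. F3 is annulated on one ring only with 3-methylbut-2-enal 4 (at most 1 equiv, EDDA, xylene, 140 °C), closing through the oxygen para to the ketone; unreacted F3 is recycled. The sequence comes back to the route at 10.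

Further compounds
F1 | step 5 | isobutyrylfilicinic acid, 3,5-dihydroxy-4,4-dimethyl-2-(2-methylpropanoyl)cyclohexa-2,5-dien-1-one | CC(C)C(=O)C1=C(O)C(C)(C)C(O)=CC1=O
F2 | step 2 | 1-{2,6-dihydroxy-4-[(2-methylbut-3-yn-2-yl)oxy]phenyl}-2-methylpropan-1-one | CC(C)C(=O)c1c(O)cc(OC(C)(C)C#C)cc1O
F3 | step 4 | bis[2,4,6-trihydroxy-3-(2-methylpropanoyl)phenyl]methane | CC(C)C(=O)c1c(O)cc(O)c(Cc2c(O)cc(O)c(C(=O)C(C)C)c2O)c1O
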